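**Retrosynthetic overview**
- Feature: in the 2-aryl-2,3-dihydrobenzofuran, the C2–C3 bond joins the benzylic ether carbon C2 (bonded to O1 and the guaiacyl ring C) to C3, which carries an ester-level carbon (the CH2OH) and the benzo carbon C3a. This is the pattern left by a 1,5 C–H insertion of an aryl(alkoxycarbonyl)carbene into an aryl benzyl ether.
- Disconnections, last to first: the two phenol O–Si bonds; C5–CH2 of the propyl chain (B-alkyl Suzuki–Miyaura coupling of a C5 bromide with the 9-BBN adduct of O-silylated allyl ferulate); CH2OH from CO2Me; C2–C3 (carbene insertion of an aryldiazoacetate).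
- The diazo ester comes from 5-bromo-2-hydroxy-3-methoxybenzaldehyde by Mitsunobu etherification with a silylated vanillyl alcohol, CHO to CH2CO2Me homologation and diazo transfer.
- Ring order: both benzene rings of the core (ring A, ring C) and the cinnamate are bought; the dihydrofuran (ring B) is the only ring made, in step 7, together with both stereocentres.
- Protecting groups: both phenols travel as triisopropylsilyl ethers, since an aryl tert-butyldimethylsilyl ether would be at risk towards the methoxide, DBU and aqueous phosphate used; the C3 hydroxymethyl is left free in the coupling.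

Key step: step 7

Remark: the S-configured catalyst is taken to deliver 2R by analogy with related 2-aryl closures; should the insertion favour 2S, Rh2(R-PTTL)4 is used in the same step.

**Route**

Step 1
Reactants: 1 vanillin
Product: 2 3-methoxy-4-[(triisopropylsilyl)oxy]benzaldehyde
Conditions: TIPSCl, imidazole, DMF, rt
Reagents that add atoms: triisopropylsilyl chloride (TIPSCl), CC(C)[Si](Cl)(C(C)C)C(C)C
Why: Imidazole-promoted silylation of the only OH group gives a hindered aryl silyl ether that should survive the later basic steps (phenol silylation).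

Step 2
Reactants: 2 3-methoxy-4-[(triisopropylsilyl)oxy]benzaldehyde
Product: 3 {3-methoxy-4-[(triisopropylsilyl)oxy]phenyl}methanol
Conditions: NaBH4, THF/MeOH, 0 °C
Reagents that add atoms: none
Why: Borohydride reduction of the aryl aldehyde to the benzylic alcohol should leave the silyl ether untouched at 0 °C (carbonyl reduction).

Step 3
Reactants: 3 {3-methoxy-4-[(triisopropylsilyl)oxy]phenyl}methanol; 4 5-bromo-2-hydroxy-3-methoxybenzaldehyde
Product: 5 5-bromo-3-methoxy-2-({3-methoxy-4-[(triisopropylsilyl)oxy]benzyl}oxy)benzaldehyde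
Conditions: PPh3, DIAD, THF, 0 °C → rt
Reagents that add atoms: none
Why: Mitsunobu etherification, in which the acidic salicylaldehyde phenol displaces the oxyphosphonium ion of the primary benzylic alcohol, so the unstable 4-silyloxybenzyl bromide is avoided.

Step 4
Reactants: 5 5-bromo-3-methoxy-2-({3-methoxy-4-[(triisopropylsilyl)oxy]benzyl}oxy)benzaldehyde
Product: 6 5-bromo-1-methoxy-3-(2-methoxyvinyl)-2-({3-methoxy-4-[(triisopropylsilyl)oxy]benzyl}oxy)benzene (E/Z mixture)
Conditions: (methoxymethyl)triphenylphosphonium chloride, NaN(SiMe3)2, THF, 0 °C; then 5, 0 °C → rt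
Reagents that add atoms: (methoxymethyl)triphenylphosphonium chloride, COC[P+](c1ccccc1)(c1ccccc1)c1ccccc1.[Cl-]
Why: Wittig methoxymethylenation of the aryl aldehyde with the non-stabilised ylide should give the enol ether, whose E/Z ratio is irrelevant because both isomers converge in step 5.

Step 5
Reactants: 6 5-bromo-1-methoxy-3-(2-methoxyvinyl)-2-({3-methoxy-4-[(triisopropylsilyl)oxy]benzyl}oxy)benzene (E/Z mixture)
Product: 7 methyl 2-[5-bromo-3-methoxy-2-({3-methoxy-4-[(triisopropylsilyl)oxy]benzyl}oxy)phenyl]acetate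
Conditions: pyridinium chlorochromate [C5H5NH][CrO3Cl] (2 equiv), 4 Å molecular sieves, CH2Cl2, rt
Reagents that add atoms: pyridinium chlorochromate, [O-][Cr](=O)(=O)Cl.c1cc[nH+]cc1
Why: Chlorochromate oxidation of an enol ether to an ester, in which protonation at the benzylic carbon gives an oxocarbenium ion that is trapped by chlorochromate and loses tetravalent chromium to leave the methyl ester, completing the one-carbon homologation.

Step 6
Reactants: 7 methyl 2-[5-bromo-3-methoxy-2-({3-methoxy-4-[(triisopropylsilyl)oxy]benzyl}oxy)phenyl]acetate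
Product: 8 methyl 2-[5-bromo-3-methoxy-2-({3-methoxy-4-[(triisopropylsilyl)oxy]benzyl}oxy)phenyl]-2-diazoacetate
Conditions: 4-acetamidobenzenesulfonyl azide (p-ABSA), DBU, MeCN, 0 °C → rt
Reagents that add atoms: 4-acetamidobenzenesulfonyl azide, CC(=O)Nc1ccc(cc1)S(=O)(=O)N=[N+]=[N-]
Why: Regitz diazo transfer from the sulfonyl azide to the DBU-generated arylacetate enolate should give the aryldiazoacetate, and DBU in dry acetonitrile should not cleave the aryl silyl ether.

Step 7
Reactants: 8 methyl 2-[5-bromo-3-methoxy-2-({3-methoxy-4-[(triisopropylsilyl)oxy]benzyl}oxy)phenyl]-2-diazoacetate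
Product: 10 methyl (2R,3R)-5-bromo-7-methoxy-2-{3-methoxy-4-[(triisopropylsilyl)oxy]phenyl}-2,3-dihydrobenzofuran-3-carboxylate (trans ester), via cis ester 9 (not isolated)
Conditions: Rh2(S-PTTL)4 (2 mol%), toluene, −60 °C; then NaOMe (0.3 equiv) in MeOH, 0 °C; aq. NH4Cl
Reagents that add atoms: none
Why: The divalent-rhodium dimer Rh2(S-PTTL)4 expels N2 from the aryldiazoacetate to give an electrophilic donor–acceptor carbene, whose carbon takes the benzylic C–H bond of the ortho ether through a three-centre, hydride-transfer-like transition state and forms C2–C3 with retention at C2. The closest known reaction type is the dirhodium carboxylate-catalysed enantioselective intramolecular C–H insertion of aryldiazoacetates into aryl benzyl ethers, which gives cis-2-aryl-2,3-dihydrobenzofuran-3-carboxylates. Ring B closes by C–C bond formation as a 1,5-insertion, the carbene carbon becoming C3 and the OCH2 carbon C2, at the only activated C–H bond within reach. C2 is set by the chiral phthalimido-tert-leucinate ligands, which select one of the two enantiotopic benzylic hydrogens at −60 °C; C3 forms cis under kinetic control (9) and is then equilibrated through the ester enolate by catalytic NaOMe to the more stable trans ester, while C2 has no acidic hydrogen and keeps its configuration. The step needs insertion to outrun carbene dimerisation, attack on the arenes and any reaction at the C–Br bond, which the stabilised carbene, the para-silyloxy activation of the benzylic C–H bond and the inertness of divalent rhodium towards aryl bromides should secure. The short, cold exposure to substoichiometric methoxide should leave the hindered aryl triisopropylsilyl ether in place.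

Step 8
Reactants: 10 methyl (2R,3R)-5-bromo-7-methoxy-2-{3-methoxy-4-[(triisopropylsilyl)oxy]phenyl}-2,3-dihydrobenzofuran-3-carboxylate
Product: 11 [(2R,3S)-5-bromo-7-methoxy-2-{3-methoxy-4-[(triisopropylsilyl)oxy]phenyl}-2,3-dihydrobenzofuran-3-yl]methanol (trans)
Conditions: LiBH4, THF (MeOH 1 equiv), 0 °C → rt
Reagents that add atoms: none
Why: Borohydride reduction of the methyl ester to the primary alcohol should spare the aryl bromide, the aryl silyl ether and both stereocentres; the C3 descriptor changes from R to S only through the CIP priorities (ester reduction).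

Step 9
Reactants: 12 ferulic acid, (E)-3-(4-hydroxy-3-methoxyphenyl)acrylic acid
Product: 13 allyl (E)-3-(4-hydroxy-3-methoxyphenyl)acrylate
Conditions: allyl bromide, KHCO3, DMF, rt
Reagents that add atoms: allyl bromide, C=CCBr
Why: The weak base KHCO3 forms only the carboxylate, so SN2 alkylation with allyl bromide should give the allyl ester and leave the phenol free (carboxylate O-alkylation).

Step 10
Reactants: 13 allyl (E)-3-(4-hydroxy-3-methoxyphenyl)acrylate
Product: 14 allyl (E)-3-{3-methoxy-4-[(triisopropylsilyl)oxy]phenyl}acrylate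
Conditions: TIPSCl, imidazole, DMF, rt
Reagents that add atoms: triisopropylsilyl chloride (TIPSCl), CC(C)[Si](Cl)(C(C)C)C(C)C
Why: Imidazole-promoted silylation masks the acidic phenol so that it neither consumes 9-BBN nor forms a phenoxide in the coupling (phenol silylation).

Step 11
Reactants: 11 [(2R,3S)-5-bromo-7-methoxy-2-{3-methoxy-4-[(triisopropylsilyl)oxy]phenyl}-2,3-dihydrobenzofuran-3-yl]methanol; 14 allyl (E)-3-{3-methoxy-4-[(triisopropylsilyl)oxy]phenyl}acrylate
Product: 16 3-[(2R,3S)-3-(hydroxymethyl)-7-methoxy-2-{3-methoxy-4-[(triisopropylsilyl)oxy]phenyl}-2,3-dihydrobenzofuran-5-yl]propyl (E)-3-{3-methoxy-4-[(triisopropylsilyl)oxy]phenyl}acrylate, via B-alkyl-9-BBN adduct 15 (not isolated)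
Conditions: 14 (1.5 equiv), 9-BBN dimer (slight excess of B–H over 14), THF, 0 °C → rt; then 3 M aq. K3PO4, 11, Pd(OAc)2 (5 mol%), SPhos (10 mol%), THF/H2O, 60 °C
Reagents that add atoms: none
Why: 9-BBN hydroborates only the terminal allyl alkene (anti-Markovnikov) and not the conjugated cinnamate alkene or the esters, and the B-alkyl-9-BBN then undergoes phosphate-promoted transmetalation in a B-alkyl Suzuki–Miyaura coupling at the electron-rich C5–Br bond, with SPhos speeding oxidative addition and complete consumption of 14 preventing allyl ester ionisation by zerovalent palladium.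

Step 12
Reactants: 16 3-[(2R,3S)-3-(hydroxymethyl)-7-methoxy-2-{3-methoxy-4-[(triisopropylsilyl)oxy]phenyl}-2,3-dihydrobenzofuran-5-yl]propyl (E)-3-{3-methoxy-4-[(triisopropylsilyl)oxy]phenyl}acrylate
Product: 17 3-[(2R,3S)-3-(hydroxymethyl)-2-(4-hydroxy-3-methoxyphenyl)-7-methoxy-2,3-dihydrobenzofuran-5-yl]propyl (E)-3-(4-hydroxy-3-methoxyphenyl)acrylate (CNP0149450.1)
Conditions: Bu4NF (2.5 equiv), AcOH (2.5 equiv), THF, 0 °C
Reagents that add atoms: none
Why: Fluoride cleaves both aryl triisopropylsilyl ethers because phenoxide is a good leaving group from silicon, and the acetic acid buffer should protect the feruloyl ester and the 2-(4-hydroxyaryl)dihydrobenzofuran from base (fluoride desilylation).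

**Compound list**
1 | vanillin (4-hydroxy-3-methoxybenzaldehyde) | COc1cc(C=O)ccc1O | starting material
2 | 3-methoxy-4-[(triisopropylsilyl)oxy]benzaldehyde | COc1cc(C=O)ccc1O[Si](C(C)C)(C(C)C)C(C)C | intermediate
3 | {3-methoxy-4-[(triisopropylsilyl)oxy]phenyl}methanol | COc1cc(CO)ccc1O[Si](C(C)C)(C(C)C)C(C)C | intermediate
4 | 5-bromo-2-hydroxy-3-methoxybenzaldehyde | COc1cc(Br)cc(C=O)c1O | starting material
5 | 5-bromo-3-methoxy-2-({3-methoxy-4-[(triisopropylsilyl)oxy]benzyl}oxy)benzaldehyde | COc1cc(Br)cc(C=O)c1OCc1ccc(O[Si](C(C)C)(C(C)C)C(C)C)c(OC)c1 | intermediate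
6 | 5-bromo-1-methoxy-3-(2-methoxyvinyl)-2-({3-methoxy-4-[(triisopropylsilyl)oxy]benzyl}oxy)benzene, E/Z mixture (alkene geometry left undefined) | COC=Cc1cc(Br)cc(OC)c1OCc1ccc(O[Si](C(C)C)(C(C)C)C(C)C)c(OC)c1 | intermediate
7 | methyl 2-[5-bromo-3-methoxy-2-({3-methoxy-4-[(triisopropylsilyl)oxy]benzyl}oxy)phenyl]acetate | COC(=O)Cc1cc(Br)cc(OC)c1OCc1ccc(O[Si](C(C)C)(C(C)C)C(C)C)c(OC)c1 | intermediate
8 | methyl 2-[5-bromo-3-methoxy-2-({3-methoxy-4-[(triisopropylsilyl)oxy]benzyl}oxy)phenyl]-2-diazoacetate | COC(=O)C(=[N+]=[N-])c1cc(Br)cc(OC)c1OCc1ccc(O[Si](C(C)C)(C(C)C)C(C)C)c(OC)c1 | intermediate (key-step precursor)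
9 | methyl (2R,3S)-5-bromo-7-methoxy-2-{3-methoxy-4-[(triisopropylsilyl)oxy]phenyl}-2,3-dihydrobenzofuran-3-carboxylate (cis) | Brc1cc(OC)c2c(c1)[C@H](C(=O)OC)[C@H](c3ccc(O[Si](C(C)C)(C(C)C)C(C)C)c(OC)c3)O2 | intermediate (not isolated)
10 | methyl (2R,3R)-5-bromo-7-methoxy-2-{3-methoxy-4-[(triisopropylsilyl)oxy]phenyl}-2,3-dihydrobenzofuran-3-carboxylate (trans) | Brc1cc(OC)c2c(c1)[C@@H](C(=O)OC)[C@H](c3ccc(O[Si](C(C)C)(C(C)C)C(C)C)c(OC)c3)O2 | intermediate (key-step product)
11 | [(2R,3S)-5-bromo-7-methoxy-2-{3-methoxy-4-[(triisopropylsilyl)oxy]phenyl}-2,3-dihydrobenzofuran-3-yl]methanol (trans) | Brc1cc(OC)c2c(c1)[C@@H](CO)[C@H](c3ccc(O[Si](C(C)C)(C(C)C)C(C)C)c(OC)c3)O2 | intermediate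
12 | ferulic acid, (E)-3-(4-hydroxy-3-methoxyphenyl)acrylic acid | COc1cc(/C=C/C(=O)O)ccc1O | starting material
13 | allyl (E)-3-(4-hydroxy-3-methoxyphenyl)acrylate | COc1cc(/C=C/C(=O)OCC=C)ccc1O | intermediate
14 | allyl (E)-3-{3-methoxy-4-[(triisopropylsilyl)oxy]phenyl}acrylate | COc1cc(/C=C/C(=O)OCC=C)ccc1O[Si](C(C)C)(C(C)C)C(C)C | intermediate
15 | 3-(9-borabicyclo[3.3.1]nonan-9-yl)propyl (E)-3-{3-methoxy-4-[(triisopropylsilyl)oxy]phenyl}acrylate | COc1cc(/C=C/C(=O)OCCCB2C3CCCC2CCC3)ccc1O[Si](C(C)C)(C(C)C)C(C)C | intermediate (not isolated)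
16 | 3-[(2R,3S)-3-(hydroxymethyl)-7-methoxy-2-{3-methoxy-4-[(triisopropylsilyl)oxy]phenyl}-2,3-dihydrobenzofuran-5-yl]propyl (E)-3-{3-methoxy-4-[(triisopropylsilyl)oxy]phenyl}acrylate | COc1cc(/C=C/C(=O)OCCCc2cc(OC)c3c(c2)[C@@H](CO)[C@H](c2ccc(O[Si](C(C)C)(C(C)C)C(C)C)c(OC)c2)O3)ccc1O[Si](C(C)C)(C(C)C)C(C)C | intermediate
17 | 3-[(2R,3S)-3-(hydroxymethyl)-2-(4-hydroxy-3-methoxyphenyl)-7-methoxy-2,3-dihydrobenzofuran-5-yl]propyl (E)-3-(4-hydroxy-3-methoxyphenyl)acrylate | COc1cc(/C=C/C(=O)OCCCc2cc(OC)c3c(c2)[C@@H](CO)[C@H](c2ccc(O)c(OC)c2)O3)ccc1O | target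

**Totals**
Total step count: 12. Longest linear sequence: 10 steps (1 → 17 through steps 1–8, 11 and 12); steps 9 and 10 form the side branch.

**Steps most likely to fail**

Step 7 (carbene insertion and epimerisation). The 7-methoxy group flanking the ether oxygen may twist the benzyloxy arm so that the catalyst discriminates poorly between the two enantiotopic benzylic hydrogens. The methoxide equilibration may also erode C2 by reversible ring opening of the ester enolate (retro-oxa-Michael), or begin to strip the aryl silyl ether. The fallback replaces catalyst control by auxiliary control and needs no epimerisation. It sets out from 7: mild hydrolysis with Me3SnOH in 1,2-dichloroethane at 80 °C should give 2-[5-bromo-3-methoxy-2-({3-methoxy-4-[(triisopropylsilyl)oxy]benzyl}oxy)phenyl]acetic acid F1. Esterification (EDC·HCl, DMAP, CH2Cl2) with (R)-2-hydroxy-1-(pyrrolidin-1-yl)propan-1-one (from methyl (R)-lactate and pyrrolidine) should give the lactamide arylacetate F2. Diazo transfer (p-ABSA, DBU, MeCN) should give the lactamide aryldiazoacetate F3. Insertion with Rh2(DOSP)4 (enantiomer chosen to match the auxiliary) in CH2Cl2 is expected to give the trans (2R,3R) lactamide ester F4 directly, as one of two diastereomers that can be separated by chromatography, so that stereochemical purity no longer rests on the catalyst alone. If this pairing induced 2S, the (S)-lactamide with its matched catalyst would be used. LiBH4 reduction of F4 removes the auxiliary and comes back to the route at 11.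

Step 11 (hydroboration and B-alkyl coupling). Oxidative addition into the electron-rich aryl bromide may be slow enough that protodeboronation of the alkylborane, hydrolysis of the cinnamate ester by the aqueous base, or ionisation of residual allyl ester by zerovalent palladium win. The fallback separates C–C bond formation from ester formation and sets out from 11. TBSCl and imidazole should give the silyl ether tert-butyl{[(2R,3S)-5-bromo-7-methoxy-2-{3-methoxy-4-[(triisopropylsilyl)oxy]phenyl}-2,3-dihydrobenzofuran-3-yl]methoxy}dimethylsilane F5. Migita–Kosugi–Stille allylation (Bu3SnCH2CH=CH2, Pd(PPh3)4, DMF, 100 °C) should give the 5-allyl compound F6. Hydroboration with 9-BBN and oxidation with NaBO3·4H2O should give the 3-arylpropan-1-ol F7. Steglich esterification (EDC·HCl, DMAP, CH2Cl2) with (E)-3-{3-methoxy-4-[(triisopropylsilyl)oxy]phenyl}acrylic acid F8, made from 14 by deallylation with Pd(PPh3)4 and morpholine, should give the tris-silylated ester F9. Desilylation of F9 under the conditions of step 12 comes back to the route at 17.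

Step 5 (chlorochromate oxidation of the enol ether). The electron-rich styrenyl enol ether may suffer oxidative cleavage of its C=C bond back to aldehyde 5, or the acidic chromium reagent may ionise the electron-rich benzyl aryl ether. The fallback replaces the direct oxidation by hydrolysis, oxidation and esterification and sets out from 6. Hydrolysis under near-neutral conditions (Hg(OAc)2, THF/H2O, 0 °C, then aqueous KI) should give 2-[5-bromo-3-methoxy-2-({3-methoxy-4-[(triisopropylsilyl)oxy]benzyl}oxy)phenyl]acetaldehyde F10. Pinnick oxidation (NaClO2, NaH2PO4, 2-methyl-2-butene, t-BuOH/H2O) should give the arylacetic acid F1, the acid already described in the fallback for step 7. Methylation with trimethylsilyldiazomethane in toluene/MeOH comes back to the route at 7.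

**Further compounds**
F1 | step 7 | 2-[5-bromo-3-methoxy-2-({3-methoxy-4-[(triisopropylsilyl)oxy]benzyl}oxy)phenyl]acetic acid | OC(=O)Cc1cc(Br)cc(OC)c1OCc1ccc(O[Si](C(C)C)(C(C)C)C(C)C)c(OC)c1
F2 | step 7 | (R)-1-oxo-1-(pyrrolidin-1-yl)propan-2-yl 2-[5-bromo-3-methoxy-2-({3-methoxy-4-[(triisopropylsilyl)oxy]benzyl}oxy)phenyl]acetate | C[C@@H](OC(=O)Cc1cc(Br)cc(OC)c1OCc1ccc(O[Si](C(C)C)(C(C)C)C(C)C)c(OC)c1)C(=O)N1CCCC1
F3 | step 7 | (R)-1-oxo-1-(pyrrolidin-1-yl)propan-2-yl 2-[5-bromo-3-methoxy-2-({3-methoxy-4-[(triisopropylsilyl)oxy]benzyl}oxy)phenyl]-2-diazoacetate | C[C@@H](OC(=O)C(=[N+]=[N-])c1cc(Br)cc(OC)c1OCc1ccc(O[Si](C(C)C)(C(C)C)C(C)C)c(OC)c1)C(=O)N1CCCC1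
F4 | step 7 | (R)-1-oxo-1-(pyrrolidin-1-yl)propan-2-yl (2R,3R)-5-bromo-7-methoxy-2-{3-methoxy-4-[(triisopropylsilyl)oxy]phenyl}-2,3-dihydrobenzofuran-3-carboxylate (trans) | Brc1cc(OC)c2c(c1)[C@@H](C(=O)O[C@H](C)C(=O)N3CCCC3)[C@H](c3ccc(O[Si](C(C)C)(C(C)C)C(C)C)c(OC)c3)O2
F5 | step 11 | tert-butyl{[(2R,3S)-5-bromo-7-methoxy-2-{3-methoxy-4-[(triisopropylsilyl)oxy]phenyl}-2,3-dihydrobenzofuran-3-yl]methoxy}dimethylsilane | Brc1cc(OC)c2c(c1)[C@@H](CO[Si](C)(C)C(C)(C)C)[C@H](c3ccc(O[Si](C(C)C)(C(C)C)C(C)C)c(OC)c3)O2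
F6 | step 11 | {[(2R,3S)-5-allyl-7-methoxy-2-{3-methoxy-4-[(triisopropylsilyl)oxy]phenyl}-2,3-dihydrobenzofuran-3-yl]methoxy}(tert-butyl)dimethylsilane | C=CCc1cc(OC)c2c(c1)[C@@H](CO[Si](C)(C)C(C)(C)C)[C@H](c3ccc(O[Si](C(C)C)(C(C)C)C(C)C)c(OC)c3)O2
F7 | step 11 | 3-[(2R,3S)-3-{[(tert-butyldimethylsilyl)oxy]methyl}-7-methoxy-2-{3-methoxy-4-[(triisopropylsilyl)oxy]phenyl}-2,3-dihydrobenzofuran-5-yl]propan-1-ol | OCCCc1cc(OC)c2c(c1)[C@@H](CO[Si](C)(C)C(C)(C)C)[C@H](c3ccc(O[Si](C(C)C)(C(C)C)C(C)C)c(OC)c3)O2
F8 | step 11 | (E)-3-{3-methoxy-4-[(triisopropylsilyl)oxy]phenyl}acrylic acid | COc1cc(/C=C/C(=O)O)ccc1O[Si](C(C)C)(C(C)C)C(C)C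
F9 | step 11 | 3-[(2R,3S)-3-{[(tert-butyldimethylsilyl)oxy]methyl}-7-methoxy-2-{3-methoxy-4-[(triisopropylsilyl)oxy]phenyl}-2,3-dihydrobenzofuran-5-yl]propyl (E)-3-{3-methoxy-4-[(triisopropylsilyl)oxy]phenyl}acrylate | COc1cc(/C=C/C(=O)OCCCc2cc(OC)c3c(c2)[C@@H](CO[Si](C)(C)C(C)(C)C)[C@H](c2ccc(O[Si](C(C)C)(C(C)C)C(C)C)c(OC)c2)O3)ccc1O[Si](C(C)C)(C(C)C)C(C)C
F10 | step 5 | 2-[5-bromo-3-methoxy-2-({3-methoxy-4-[(triisopropylsilyl)oxy]benzyl}oxy)phenyl]acetaldehyde | O=CCc1cc(Br)cc(OC)c1OCc1ccc(O[Si](C(C)C)(C(C)C)C(C)C)c(OC)c1
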